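Ring A (C4a, C5, C6, C7, C8, C8a) is hexasubstituted: oxygen on C5 and C7 (meta), prenyl on C6 and C8, fused to pyranone ring C. This is the pattern a ketene/siloxyalkyne benzannulation delivers, so ring A is disconnected from a preformed 3-aryl-4-pyranone. In one operation a photo-Wolff rearrangement converts a pyranonyl α-diazo ketone into a pyranonyl(prenyl)ketene that captures a prenylated siloxyalkyne and closes ring A (C8–C8a by the Wolff shift, then C5–C6, C7–C8, C4a–C5). The precursor is a 5-(chromenyl)-4-pyranone carrying a 2-diazo-5-methylhex-4-enoyl chain on C2; both phenols travel as triisopropylsilyl ethers and fall together in the last step.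

Key step: step 13

Remarks on the chemistry:
- Isoflavone numbering is used for 26 and 27; pyranone C2 and C3 of the precursors become C8a and C4a.
- The 4'-oxygen is carried as a triisopropylsilyl ether instead of an acetal, so that no acid meets the prenyl groups beside free phenols at the end and one fluoride step finishes the synthesis.
- Irradiation is placed near 420 nm, where only the diazo ketone should absorb, because a 2H-chromene opens photochemically under UV light.
- The target has no stereocentre; the stereogenic carbons of 13, 15, 23 and 25 are racemic and transient.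
- No error was found in the target, precursor or product structures; all ring-A positions were checked against the connectivity of the two annulation partners.

Step 1
Reactants: 1 4-bromoresorcinol (4-bromobenzene-1,3-diol)
Product: 2 2-bromo-5-[(triisopropylsilyl)oxy]phenol
Conditions: TIPSCl (1.0 equiv), imidazole, CH2Cl2, −20 → 0 °C
Reagents that add atoms: chlorotriisopropylsilane (TIPSCl), CC(C)[Si](Cl)(C(C)C)C(C)C
Why: Imidazole-mediated silyl ether formation should be site-selective, because the bulky silyl chloride reaches the open hydroxyl para to bromine far more easily than the hydroxyl shielded and deactivated by the ortho bromine.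

Step 2
Reactants: 2 2-bromo-5-[(triisopropylsilyl)oxy]phenol; 3 3-chloro-3-methylbut-1-yne
Product: 4 {4-bromo-3-[(2-methylbut-3-yn-2-yl)oxy]phenoxy}triisopropylsilane
Conditions: DBU, CuCl2·2H2O (cat.), MeCN, 0 °C
Reagents that add atoms: none
Why: Copper-catalysed O-propargylation of a phenol by a tertiary propargylic chloride (Godfrey etherification) runs through a copper acetylide-derived electrophile at 0 °C, conditions under which the aryl silyl ether and the aryl bromide are inert.

Step 3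
Reactants: 4 {4-bromo-3-[(2-methylbut-3-yn-2-yl)oxy]phenoxy}triisopropylsilane
Product: 5 8-bromo-2,2-dimethyl-5-[(triisopropylsilyl)oxy]-2H-chromene
Conditions: o-xylene, 140 °C
Reagents that add atoms: none
Why: The aryl propargyl ether Claisen rearrangement can only go to the free ortho carbon between the two oxygens (the other ortho carbon bears bromine), and the usual hydrogen shift and oxa-6π ring closure then give the 2,2-dimethyl-2H-chromene.

Step 4
Reactants: 5 8-bromo-2,2-dimethyl-5-[(triisopropylsilyl)oxy]-2H-chromene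
Product: 6 2-{2,2-dimethyl-5-[(triisopropylsilyl)oxy]-2H-chromen-8-yl}-4,4,5,5-tetramethyl-1,3,2-dioxaborolane
Conditions: B2pin2, Pd(dppf)Cl2 (3 mol %), KOAc, 1,4-dioxane, 90 °C
Reagents that add atoms: bis(pinacolato)diboron, CC1(C)OB(OC1(C)C)B1OC(C)(C)C(C)(C)O1
Why: Miyaura borylation of an aryl bromide with the weak base KOAc suppresses biaryl formation and leaves the silyl ether and the chromene alkene untouched.

Step 5
Reactants: 7 kojic acid (5-hydroxy-2-(hydroxymethyl)-4H-pyran-4-one)
Product: 8 6-(hydroxymethyl)-4-oxo-4H-pyran-3-yl trifluoromethanesulfonate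
Conditions: PhNTf2, Et3N, DMF, 0 → 20 °C
Reagents that add atoms: N-phenylbis(trifluoromethanesulfonimide), O=S(=O)(N(c1ccccc1)S(=O)(=O)C(F)(F)F)C(F)(F)F
Why: Only the acidic enolic 5-OH is deprotonated by Et3N, and the mild triflyl donor sulfonylates that oxyanion while the neutral primary alcohol does not react (chemoselective enol triflate formation).

Step 6
Reactants: 8 6-(hydroxymethyl)-4-oxo-4H-pyran-3-yl trifluoromethanesulfonate; 6 2-{2,2-dimethyl-5-[(triisopropylsilyl)oxy]-2H-chromen-8-yl}-4,4,5,5-tetramethyl-1,3,2-dioxaborolane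
Product: 9 5-{2,2-dimethyl-5-[(triisopropylsilyl)oxy]-2H-chromen-8-yl}-2-(hydroxymethyl)-4H-pyran-4-one
Conditions: Pd(OAc)2 (3 mol %), SPhos (6 mol %), K3PO4, THF/H2O, 50 °C
Reagents that add atoms: none
Why: Suzuki–Miyaura coupling should work because the α-triflyloxy enone adds oxidatively with ease, the bulky biaryl phosphine handles the ortho-alkoxy boronate, and phosphate base spares the aryl silyl ether and tolerates the free alcohol.

Step 7
Reactants: 9 5-{2,2-dimethyl-5-[(triisopropylsilyl)oxy]-2H-chromen-8-yl}-2-(hydroxymethyl)-4H-pyran-4-one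
Product: 10 5-{2,2-dimethyl-5-[(triisopropylsilyl)oxy]-2H-chromen-8-yl}-4-oxo-4H-pyran-2-carbaldehyde
Conditions: Dess–Martin periodinane, CH2Cl2, 0 → 20 °C
Reagents that add atoms: none
Why: Dess–Martin oxidation takes the primary allylic-type alcohol to the aldehyde without over-oxidation and without touching the chromene alkene or the silyl ether.

Step 8
Reactants: 10 5-{2,2-dimethyl-5-[(triisopropylsilyl)oxy]-2H-chromen-8-yl}-4-oxo-4H-pyran-2-carbaldehyde; 11 5-bromo-2-methylpent-2-ene
Product: 13 rac-5-{2,2-dimethyl-5-[(triisopropylsilyl)oxy]-2H-chromen-8-yl}-2-(1-hydroxy-5-methylhex-4-en-1-yl)-4H-pyran-4-one, via homoprenylmagnesium bromide 12 (not isolated)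
Conditions: 11, Mg, THF, 20 °C; then 10, THF, −78 °C; aq. NH4Cl
Reagents that add atoms: magnesium, [Mg] (present only in 12)
Why: Grignard 1,2-addition to the strongly electrophilic aldehyde at −78 °C should far outpace attack on the vinylogous-ester carbonyl of the pyranone; the new carbinol centre forms without control (racemic) and is erased in step 9.

Step 9
Reactants: 13 rac-5-{2,2-dimethyl-5-[(triisopropylsilyl)oxy]-2H-chromen-8-yl}-2-(1-hydroxy-5-methylhex-4-en-1-yl)-4H-pyran-4-one
Product: 14 5-{2,2-dimethyl-5-[(triisopropylsilyl)oxy]-2H-chromen-8-yl}-2-(5-methylhex-4-enoyl)-4H-pyran-4-one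
Conditions: Dess–Martin periodinane, CH2Cl2, 0 → 20 °C
Reagents that add atoms: none
Why: Dess–Martin oxidation of the secondary alcohol gives the homoprenyl ketone under neutral conditions that leave both trisubstituted alkenes and the silyl ether alone.

Step 10
Reactants: 14 5-{2,2-dimethyl-5-[(triisopropylsilyl)oxy]-2H-chromen-8-yl}-2-(5-methylhex-4-enoyl)-4H-pyran-4-one
Product: 16 2-diazo-1-{5-[2,2-dimethyl-5-(triisopropylsilyloxy)-2H-chromen-8-yl]-4-oxo-4H-pyran-2-yl}-5-methylhex-4-en-1-one, via trifluoroacetyl diketone 15 (not isolated)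
Conditions: LiN(SiMe3)2, THF, −78 °C; CF3CO2CH2CF3, −78 °C; 5% aq. HCl wash; then 4-AcNHC6H4SO2N3, Et3N, H2O (1 equiv), MeCN, 20 °C
Reagents that add atoms: 4-acetamidobenzenesulfonyl azide, CC(=O)Nc1ccc(cc1)S(=O)(=O)N=[N+]=[N-]; 2,2,2-trifluoroethyl trifluoroacetate, O=C(OCC(F)(F)F)C(F)(F)F (its CF3CO group is carried only by 15)
Why: Detrifluoroacetylative diazo transfer (Danheiser protocol, a Regitz-type transfer) works on ketones that resist direct transfer, because the kinetic enolate at the only enolisable CH2 is trifluoroacetylated and the activated diketone then exchanges its CF3CO group for N2.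

Step 11
Reactants: 17 4-methylpent-3-enoic acid
Product: 18 ethyl 4-methylpent-3-enoate
Conditions: EtI, K2CO3, DMF, 20 °C
Reagents that add atoms: iodoethane, CCI
Why: SN2 O-alkylation of the carboxylate is chosen over acid-catalysed esterification, which would lactonise this β,γ-unsaturated acid, and the weak base should not move the double bond into conjugation.

Step 12
Reactants: 18 ethyl 4-methylpent-3-enoate
Product: 21 triisopropyl[(5-methylhex-4-en-1-yn-1-yl)oxy]silane, via lithium dibromoenolate 19 (not isolated), via lithium ynolate 20 (not isolated)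
Conditions: CH2Br2, lithium 2,2,6,6-tetramethylpiperidide, THF, −78 °C; 18; LiN(SiMe3)2, −78 °C; n-BuLi, −78 → 20 °C; TIPSCl, −78 → 0 °C
Reagents that add atoms: dibromomethane, BrCBr; chlorotriisopropylsilane, CC(C)[Si](Cl)(C(C)C)C(C)C; n-butyllithium, [Li]CCCC (with LiN(SiMe3)2 the source of the lithium in 19 and 20)
Why: Kowalski ester homologation: LiCHBr2 adds to the ester, bromine–lithium exchange on the dibromo enolate triggers a carbenoid 1,2-shift to the ynolate, and the bulky silyl chloride traps it on oxygen.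

Step 13
Reactants: 16 2-diazo-1-{5-[2,2-dimethyl-5-(triisopropylsilyloxy)-2H-chromen-8-yl]-4-oxo-4H-pyran-2-yl}-5-methylhex-4-en-1-one; 21 triisopropyl[(5-methylhex-4-en-1-yn-1-yl)oxy]silane
Product: 26 3-{2,2-dimethyl-5-[(triisopropylsilyl)oxy]-2H-chromen-8-yl}-5-hydroxy-6,8-bis(3-methylbut-2-en-1-yl)-7-[(triisopropylsilyl)oxy]-4H-chromen-4-one, via ketene 22 (not isolated), via cyclobutenone 23 (not isolated), via dienylketene 24 (not isolated), via cyclohexadienone 25 (not isolated)
Conditions: 21 (2.5 equiv), degassed ClCH2CH2Cl (0.05 M), 420 nm LED, 20 °C; then 80 °C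
Reagents that add atoms: none
Why: Light of about 420 nm, which only the diazo ketone should absorb, expels N2 and moves the pyranon-2-yl group from the acyl carbon to the diazo carbon (Wolff rearrangement, C8–C8a) to give ketene 22. Its electrophilic carbonyl carbon bonds to the nucleophilic alkyne carbon remote from oxygen (C5–C6) and its α-carbon to the silyloxy carbon (C7–C8) in a polarised [2+2] cycloaddition that gives cyclobutenone 23. At 80 °C 23 opens by reversible 4π electrocyclic ring opening to dienylketene 24, ring A then closes by thermal 6π electrocyclisation of the ketene carbon onto the pyranone C3–H carbon (C4a–C5), and cyclohexadienone 25 enolises to the hydrogen-bonded C5 phenol. The closest known reaction type is the Danheiser benzannulation in its α-diazo ketone (photo-Wolff) form with siloxyalkynes, where an aryl, heteroaryl or alkenyl group of the diazo ketone is the two-carbon arm; here the pyranone C2=C3 bond takes that role. No stereocentre remains, since the stereogenic carbons of 23 and 25 disappear on ring opening and aromatisation. Two selectivities are needed: regiochemistry, fixed by the polarity of both partners so that the silyloxy carbon lands between the two prenyl-bearing carbons, and acyl shift in preference to 1,2-hydrogen migration at the carbene carbon, which direct excitation without metal or sensitiser favours; excess 21 outruns ketene dimerisation, and the prenyl groups, the chromene and the aryl silyl ether are spectators.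

Step 14
Reactants: 26 3-{2,2-dimethyl-5-[(triisopropylsilyl)oxy]-2H-chromen-8-yl}-5-hydroxy-6,8-bis(3-methylbut-2-en-1-yl)-7-[(triisopropylsilyl)oxy]-4H-chromen-4-one
Product: 27 Kanzonol L (5,7-dihydroxy-3-(5-hydroxy-2,2-dimethyl-2H-chromen-8-yl)-6,8-bis(3-methylbut-2-en-1-yl)-4H-chromen-4-one)
Conditions: TBAF (2.5 equiv), AcOH (2.5 equiv), THF, 0 → 20 °C
Reagents that add atoms: none
Why: Fluoride-induced cleavage of both aryl silyl ethers, buffered by AcOH so that no strongly basic phenoxide attacks the pyranone ring and no acid cyclises a prenyl group onto a neighbouring phenol.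

Compound list
1 | 4-bromoresorcinol | Oc1ccc(Br)c(O)c1 | starting material
2 | 2-bromo-5-[(triisopropylsilyl)oxy]phenol | Oc1cc(O[Si](C(C)C)(C(C)C)C(C)C)ccc1Br | intermediate
3 | 3-chloro-3-methylbut-1-yne | C#CC(C)(C)Cl | starting material
4 | {4-bromo-3-[(2-methylbut-3-yn-2-yl)oxy]phenoxy}triisopropylsilane | C#CC(C)(C)Oc1cc(O[Si](C(C)C)(C(C)C)C(C)C)ccc1Br | intermediate
5 | 8-bromo-2,2-dimethyl-5-[(triisopropylsilyl)oxy]-2H-chromene | CC1(C)C=Cc2c(O[Si](C(C)C)(C(C)C)C(C)C)ccc(Br)c2O1 | intermediate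
6 | 2-{2,2-dimethyl-5-[(triisopropylsilyl)oxy]-2H-chromen-8-yl}-4,4,5,5-tetramethyl-1,3,2-dioxaborolane | CC1(C)C=Cc2c(O[Si](C(C)C)(C(C)C)C(C)C)ccc(B3OC(C)(C)C(C)(C)O3)c2O1 | intermediate
7 | kojic acid | OCc1cc(=O)c(O)co1 | starting material
8 | 6-(hydroxymethyl)-4-oxo-4H-pyran-3-yl trifluoromethanesulfonate | OCc1cc(=O)c(OS(=O)(=O)C(F)(F)F)co1 | intermediate
9 | 5-{2,2-dimethyl-5-[(triisopropylsilyl)oxy]-2H-chromen-8-yl}-2-(hydroxymethyl)-4H-pyran-4-one | OCc1cc(=O)c(-c2ccc(O[Si](C(C)C)(C(C)C)C(C)C)c3c2OC(C)(C)C=C3)co1 | intermediate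
10 | 5-{2,2-dimethyl-5-[(triisopropylsilyl)oxy]-2H-chromen-8-yl}-4-oxo-4H-pyran-2-carbaldehyde | O=Cc1cc(=O)c(-c2ccc(O[Si](C(C)C)(C(C)C)C(C)C)c3c2OC(C)(C)C=C3)co1 | intermediate
11 | 5-bromo-2-methylpent-2-ene | CC(C)=CCCBr | starting material
12 | (4-methylpent-3-en-1-yl)magnesium bromide | CC(C)=CCC[Mg]Br | intermediate (not isolated)
13 | rac-5-{2,2-dimethyl-5-[(triisopropylsilyl)oxy]-2H-chromen-8-yl}-2-(1-hydroxy-5-methylhex-4-en-1-yl)-4H-pyran-4-one (racemic) | CC(C)=CCCC(O)c1cc(=O)c(-c2ccc(O[Si](C(C)C)(C(C)C)C(C)C)c3c2OC(C)(C)C=C3)co1 | intermediate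
14 | 5-{2,2-dimethyl-5-[(triisopropylsilyl)oxy]-2H-chromen-8-yl}-2-(5-methylhex-4-enoyl)-4H-pyran-4-one | CC(C)=CCCC(=O)c1cc(=O)c(-c2ccc(O[Si](C(C)C)(C(C)C)C(C)C)c3c2OC(C)(C)C=C3)co1 | intermediate
15 | rac-1-{5-[2,2-dimethyl-5-(triisopropylsilyloxy)-2H-chromen-8-yl]-4-oxo-4H-pyran-2-yl}-4,4,4-trifluoro-2-(3-methylbut-2-en-1-yl)butane-1,3-dione (racemic, largely enolised) | CC(C)=CCC(C(=O)C(F)(F)F)C(=O)c1cc(=O)c(-c2ccc(O[Si](C(C)C)(C(C)C)C(C)C)c3c2OC(C)(C)C=C3)co1 | intermediate (not isolated)
16 | 2-diazo-1-{5-[2,2-dimethyl-5-(triisopropylsilyloxy)-2H-chromen-8-yl]-4-oxo-4H-pyran-2-yl}-5-methylhex-4-en-1-one | CC(C)=CCC(=[N+]=[N-])C(=O)c1cc(=O)c(-c2ccc(O[Si](C(C)C)(C(C)C)C(C)C)c3c2OC(C)(C)C=C3)co1 | intermediate (key-step precursor)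
17 | 4-methylpent-3-enoic acid | CC(C)=CCC(=O)O | starting material
18 | ethyl 4-methylpent-3-enoate | CCOC(=O)CC=C(C)C | intermediate
19 | lithium 1,1-dibromo-5-methylhexa-1,4-dien-2-olate | [Li+].[O-]C(CC=C(C)C)=C(Br)Br | intermediate (not isolated)
20 | lithium 5-methylhex-4-en-1-yn-1-olate | [Li+].[O-]C#CCC=C(C)C | intermediate (not isolated)
21 | triisopropyl[(5-methylhex-4-en-1-yn-1-yl)oxy]silane | CC(C)=CCC#CO[Si](C(C)C)(C(C)C)C(C)C | intermediate
22 | 2-{5-[2,2-dimethyl-5-(triisopropylsilyloxy)-2H-chromen-8-yl]-4-oxo-4H-pyran-2-yl}-5-methylhexa-1,4-dien-1-one (pyranonyl(prenyl)ketene) | CC(C)=CCC(=C=O)c1cc(=O)c(-c2ccc(O[Si](C(C)C)(C(C)C)C(C)C)c3c2OC(C)(C)C=C3)co1 | intermediate (not isolated)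
23 | rac-4-{5-[2,2-dimethyl-5-(triisopropylsilyloxy)-2H-chromen-8-yl]-4-oxo-4H-pyran-2-yl}-2,4-bis(3-methylbut-2-en-1-yl)-3-[(triisopropylsilyl)oxy]cyclobut-2-en-1-one (racemic) | CC(C)=CCC1=C(O[Si](C(C)C)(C(C)C)C(C)C)C(CC=C(C)C)(c2cc(=O)c(-c3ccc(O[Si](C(C)C)(C(C)C)C(C)C)c4c3OC(C)(C)C=C4)co2)C1=O | intermediate (not isolated)
24 | (3E)-4-{5-[2,2-dimethyl-5-(triisopropylsilyloxy)-2H-chromen-8-yl]-4-oxo-4H-pyran-2-yl}-7-methyl-2-(3-methylbut-2-en-1-yl)-3-[(triisopropylsilyl)oxy]octa-1,3,6-trien-1-one | O=C=C(CC=C(C)C)/C(O[Si](C(C)C)(C(C)C)C(C)C)=C(/CC=C(C)C)c1cc(=O)c(-c2ccc(O[Si](C(C)C)(C(C)C)C(C)C)c3c2OC(C)(C)C=C3)co1 | intermediate (not isolated)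
25 | rac-3-{2,2-dimethyl-5-[(triisopropylsilyl)oxy]-2H-chromen-8-yl}-6,8-bis(3-methylbut-2-en-1-yl)-7-[(triisopropylsilyl)oxy]-4aH-chromene-4,5-dione (racemic) | O=C1C(CC=C(C)C)=C(O[Si](C(C)C)(C(C)C)C(C)C)C(CC=C(C)C)=C2OC=C(c3ccc(O[Si](C(C)C)(C(C)C)C(C)C)c4c3OC(C)(C)C=C4)C(=O)C12 | intermediate (not isolated)
26 | 3-{2,2-dimethyl-5-[(triisopropylsilyl)oxy]-2H-chromen-8-yl}-5-hydroxy-6,8-bis(3-methylbut-2-en-1-yl)-7-[(triisopropylsilyl)oxy]-4H-chromen-4-one | CC(C)=CCc1c(O[Si](C(C)C)(C(C)C)C(C)C)c(CC=C(C)C)c2occ(-c3ccc(O[Si](C(C)C)(C(C)C)C(C)C)c4c3OC(C)(C)C=C4)c(=O)c2c1O | intermediate (key-step product)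
27 | Kanzonol L | CC(C)=CCc1c(O)c(CC=C(C)C)c2occ(-c3ccc(O)c4c3OC(C)(C)C=C4)c(=O)c2c1O | target

Total step count: 14.
Longest linear sequence: 11 steps (steps 1, 2, 3, 4, 6, 7, 8, 9, 10, 13, 14, from 4-bromoresorcinol).

Steps most likely to fail

1. Step 13. 1,2-Hydrogen migration from the allylic CH2 to the carbene carbon may outrun the acyl shift, so that little ketene forms, and the cascade may also stall before the cyclobutenone opens. The fallback makes the same ketene without a carbene and sets out from alcohol 9. PPh3/CCl4 (CH2Cl2) should give 2-(chloromethyl)-5-{2,2-dimethyl-5-[(triisopropylsilyl)oxy]-2H-chromen-8-yl}-4H-pyran-4-one F1. Methoxycarbonylation (Pd(PPh3)2Cl2, CO 1 atm, MeOH, iPr2NEt, 60 °C) should give methyl 2-{5-[2,2-dimethyl-5-(triisopropylsilyloxy)-2H-chromen-8-yl]-4-oxo-4H-pyran-2-yl}acetate F2. LiN(SiMe3)2 (THF, −78 °C) and 1-bromo-3-methylbut-2-ene should give methyl rac-2-{5-[2,2-dimethyl-5-(triisopropylsilyloxy)-2H-chromen-8-yl]-4-oxo-4H-pyran-2-yl}-5-methylhex-4-enoate F3. Me3SnOH (ClCH2CH2Cl, 60 °C) should give rac-2-{5-[2,2-dimethyl-5-(triisopropylsilyloxy)-2H-chromen-8-yl]-4-oxo-4H-pyran-2-yl}-5-methylhex-4-enoic acid F4. 1-Chloro-N,N,2-trimethylprop-1-en-1-amine (CH2Cl2, 0 °C) should give rac-2-{5-[2,2-dimethyl-5-(triisopropylsilyloxy)-2H-chromen-8-yl]-4-oxo-4H-pyran-2-yl}-5-methylhex-4-enoyl chloride F5. Et3N in the presence of 21 then dehydrochlorinates F5 to ketene 22, where the fallback rejoins the route; thermal [2+2] addition to 23 and heating at 80 °C lead on to 26 (the known thermal ketene/siloxyalkyne resorcinol annulation).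

2. Step 12. The lithium carbenoid or amide may deprotonate the doubly activated α-CH2 of the β,γ-unsaturated ester instead of adding to its carbonyl, which would give a dienolate, move the double bond into conjugation and consume the ester. The fallback sets out from ester 18 and builds the alkyne before the oxygen is introduced. DIBAL-H (CH2Cl2, −78 °C) should give 4-methylpent-3-enal F6. CBr4/PPh3 should give 1,1-dibromo-5-methylhexa-1,4-diene F7. n-BuLi (2 equiv, THF, −78 °C) should give lithium 5-methylhex-4-en-1-yn-1-ide F8, which is oxidised in the same flask with LiOOt-Bu (from t-BuOOH and LiN(SiMe3)2) to ynolate 20, where the fallback rejoins the route before silylation to 21.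

3. Step 6. Aqueous base may cleave the S–O bond of the enol triflate, and the electron-rich ortho-alkoxy boronate may protodeboronate, both faster than transmetalation. The fallback sets out from bromide 5 and uses a base-free coupling. n-BuLi (THF, −78 °C) then Bu3SnCl should give tributyl{2,2-dimethyl-5-[(triisopropylsilyl)oxy]-2H-chromen-8-yl}stannane F9, which is coupled with triflate 8 under Stille conditions (Pd(PPh3)4, LiCl, CuI, DMF, 60 °C) and rejoins the route at 9.

Further compounds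
F1 | step 13 | 2-(chloromethyl)-5-{2,2-dimethyl-5-[(triisopropylsilyl)oxy]-2H-chromen-8-yl}-4H-pyran-4-one | ClCc1cc(=O)c(-c2ccc(O[Si](C(C)C)(C(C)C)C(C)C)c3c2OC(C)(C)C=C3)co1
F2 | step 13 | methyl 2-{5-[2,2-dimethyl-5-(triisopropylsilyloxy)-2H-chromen-8-yl]-4-oxo-4H-pyran-2-yl}acetate | COC(=O)Cc1cc(=O)c(-c2ccc(O[Si](C(C)C)(C(C)C)C(C)C)c3c2OC(C)(C)C=C3)co1
F3 | step 13 | methyl rac-2-{5-[2,2-dimethyl-5-(triisopropylsilyloxy)-2H-chromen-8-yl]-4-oxo-4H-pyran-2-yl}-5-methylhex-4-enoate | COC(=O)C(CC=C(C)C)c1cc(=O)c(-c2ccc(O[Si](C(C)C)(C(C)C)C(C)C)c3c2OC(C)(C)C=C3)co1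
F4 | step 13 | rac-2-{5-[2,2-dimethyl-5-(triisopropylsilyloxy)-2H-chromen-8-yl]-4-oxo-4H-pyran-2-yl}-5-methylhex-4-enoic acid | OC(=O)C(CC=C(C)C)c1cc(=O)c(-c2ccc(O[Si](C(C)C)(C(C)C)C(C)C)c3c2OC(C)(C)C=C3)co1
F5 | step 13 | rac-2-{5-[2,2-dimethyl-5-(triisopropylsilyloxy)-2H-chromen-8-yl]-4-oxo-4H-pyran-2-yl}-5-methylhex-4-enoyl chloride | ClC(=O)C(CC=C(C)C)c1cc(=O)c(-c2ccc(O[Si](C(C)C)(C(C)C)C(C)C)c3c2OC(C)(C)C=C3)co1
F6 | step 12 | 4-methylpent-3-enal | CC(C)=CCC=O
F7 | step 12 | 1,1-dibromo-5-methylhexa-1,4-diene | CC(C)=CCC=C(Br)Br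
F8 | step 12 | lithium 5-methylhex-4-en-1-yn-1-ide | [Li+].[C-]#CCC=C(C)C
F9 | step 6 | tributyl{2,2-dimethyl-5-[(triisopropylsilyl)oxy]-2H-chromen-8-yl}stannane | CCCC[Sn](CCCC)(CCCC)c1ccc(O[Si](C(C)C)(C(C)C)C(C)C)c2C=CC(C)(C)Oc12
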